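**Plan**
Cuts: (a) the quinone goes back to a 4-silyloxy-3-furylcyclohex-2-enone, with the oxidation level lowered on purpose. (b) The ring C=C bond between the furyl-bearing carbon and the neighbouring CH is cut together with the furan O1–C2 bond, which opens both rings to one acyclic hepta-1,6-diyne whose internal alkyne belongs to a (Z)-2-en-4-ynal. (c) The vinyl–alkynyl bond is cut (Sonogashira). (d) The carbinol–vinyl bond is cut (iodide/propiolate/aldehyde three-component aldol).
Enabling feature: furan C2 and the quinone carbon bonded to it are adjacent sp2 carbons that map onto the two carbons of a single alkyne. The quinone CH beside them lies α to a C=O, so it is the carbene carbon of an oxidised terminal alkyne. Furan O1–C5H is an aldehyde held cis to that alkyne on the furan C3=C4 bond.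
Forward order: the chain is joined first (diyne + iodoenoate) and adjusted by redox steps and acylation. The carbocycle and the furan then arise together in one gold-catalysed oxidative cascade, and desilylation and oxidation turn the carbocycle into the quinone.
Stereochemistry: the single (S)-centre comes from the catalytic enantioselective three-component aldol, which also fixes the alkene geometry that the furan closure needs, and no later step breaks a bond at it. The silyloxy carbon is carried as an epimer mixture and is erased in the last step.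

Key step: step 11

Assumption: the sense of induction in step 5 is taken from the formyl C–H···O binding model of aldehyde–oxazaborolidinium complexes (Re-face attack with the (R)-prolinol-derived catalyst). It is to be checked on the β-iodo hydroxy ester by Mosher ester analysis, and the catalyst antipode exchanged if needed.

**Route**

Step 1
Reactants: 1 5-(trimethylsilyl)pent-4-yn-1-ol
Product: 2 5-(trimethylsilyl)pent-4-ynal
Conditions: IBX (1.5 equiv), EtOAc, 75 °C
Reagents that add atoms: none
Why: IBX oxidation takes a primary alcohol to the aldehyde without over-oxidation and leaves the C-silylated alkyne untouched.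

Step 2
Reactants: 2 5-(trimethylsilyl)pent-4-ynal; 3 ethynylmagnesium bromide
Product: 4 rac-7-(trimethylsilyl)hepta-1,6-diyn-3-ol
Conditions: THF, 0 °C; aqueous work-up
Reagents that add atoms: none
Why: Grignard 1,2-addition of the acetylide to an unhindered aldehyde; the new carbinol carbon is deliberately racemic because it ends as a quinone carbonyl carbon.

Step 3
Reactants: 4 rac-7-(trimethylsilyl)hepta-1,6-diyn-3-ol
Product: 5 rac-3-(tert-butyldimethylsilyloxy)-7-(trimethylsilyl)hepta-1,6-diyne
Conditions: TBSCl, imidazole, DMF, rt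
Reagents that add atoms: tert-butyldimethylsilyl chloride (TBSCl), CC(C)(C)[Si](C)(C)Cl
Why: Standard imidazole-promoted O-silylation; the TBS ether masks a hydroxyl that would otherwise add to the gold-activated alkyne in step 11 (5-exo-dig hydroalkoxylation) and compete in the acylation of step 10.

Step 4
Reactants: 6 4-methylpent-3-en-1-ol
Product: 7 4-methylpent-3-enal
Conditions: IBX (1.3 equiv), EtOAc, 75 °C; filtered, concentrated cold, used at once
Reagents that add atoms: none
Why: IBX oxidation under essentially neutral conditions gives the β,γ-unsaturated aldehyde without moving the double bond into conjugation, provided that 7 is used at once.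

Step 5
Reactants: 7 4-methylpent-3-enal; 8 methyl propiolate
Product: 11 methyl (2Z)-2-[(1S)-1-hydroxy-4-methylpent-3-en-1-yl]-3-iodoprop-2-enoate, via silyl allenolate 9 (not isolated), via O-trimethylsilyl ether 10 (not isolated)
Conditions: TMSI (1.2 equiv), B-(o-tolyl)oxazaborolidine from (R)-α,α-diphenylprolinol activated with Tf2NH (20 mol %), CH2Cl2, −78 °C; then 1 M HCl, THF, 0 °C
Reagents that add atoms: iodotrimethylsilane (TMSI), C[Si](C)(C)I
Why: Catalytic enantioselective β-iodo Morita–Baylis–Hillman (halo-aldol) three-component coupling: TMSI adds 1,4 to 8 to give silyl allenolate 9, which attacks the Re face of 7 bound to the chiral oxazaborolidinium ion (formyl C–H···O organised complex, Si face shielded by a catalyst aryl group) to set the (S)-carbinol, and the kinetic approach of the aldehyde anti to iodine at −78 °C gives the Z alkene with iodine cis to the ester.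

Step 6
Reactants: 5 rac-3-(tert-butyldimethylsilyloxy)-7-(trimethylsilyl)hepta-1,6-diyne; 11 methyl (2Z)-2-[(1S)-1-hydroxy-4-methylpent-3-en-1-yl]-3-iodoprop-2-enoate
Product: 12 methyl (2Z)-6-(tert-butyldimethylsilyloxy)-2-[(1S)-1-hydroxy-4-methylpent-3-en-1-yl]-10-(trimethylsilyl)dec-2-ene-4,9-diynoate (both C6 epimers)
Conditions: Pd(PPh3)2Cl2 (3 mol %), CuI (6 mol %), Et3N, THF, 0 °C to rt
Reagents that add atoms: none
Why: Sonogashira coupling of a (Z)-β-iodoacrylate proceeds with retention of alkene geometry at or below room temperature, and only the free terminal alkyne of 5 can couple because the other one is capped with SiMe3.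

Step 7
Reactants: 12 methyl (2Z)-6-(tert-butyldimethylsilyloxy)-2-[(1S)-1-hydroxy-4-methylpent-3-en-1-yl]-10-(trimethylsilyl)dec-2-ene-4,9-diynoate
Product: 13 methyl (2Z)-6-(tert-butyldimethylsilyloxy)-2-[(1S)-1-hydroxy-4-methylpent-3-en-1-yl]dec-2-ene-4,9-diynoate
Conditions: K2CO3 (0.3 equiv), MeOH, 0 °C
Reagents that add atoms: none
Why: Carbonate-catalysed methanolysis (protodesilylation) cleaves the C(sp)–SiMe3 bond selectively, whereas the secondary TBS ether survives and transesterification of the methyl ester is degenerate.

Step 8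
Reactants: 13 methyl (2Z)-6-(tert-butyldimethylsilyloxy)-2-[(1S)-1-hydroxy-4-methylpent-3-en-1-yl]dec-2-ene-4,9-diynoate
Product: 14 (2E)-6-(tert-butyldimethylsilyloxy)-2-[(1S)-1-hydroxy-4-methylpent-3-en-1-yl]dec-2-ene-4,9-diyn-1-ol (CH2OH cis to the alkynyl group; the descriptor changes by priority only)
Conditions: i-Bu2AlH (DIBAL-H, 4 equiv), CH2Cl2, −78 to −30 °C; aq potassium sodium tartrate
Reagents that add atoms: none
Why: 1,2-Reduction of the conjugated ester with i-Bu2AlH gives the allylic alcohol without touching the alkynes, the alkene geometry, the silyl ether or the stereocentre.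

Step 9
Reactants: 14 (2E)-6-(tert-butyldimethylsilyloxy)-2-[(1S)-1-hydroxy-4-methylpent-3-en-1-yl]dec-2-ene-4,9-diyn-1-ol
Product: 15 (2Z)-6-(tert-butyldimethylsilyloxy)-2-[(1S)-1-hydroxy-4-methylpent-3-en-1-yl]dec-2-ene-4,9-diynal
Conditions: TEMPO (10 mol %), PhI(OAc)2 (1.1 equiv), CH2Cl2, rt
Reagents that add atoms: none
Why: Oxoammonium (TEMPO/PhI(OAc)2) oxidation discriminates on steric grounds for the primary over the secondary allylic alcohol and stops at the aldehyde, under conditions too mild to isomerise the enal.

Step 10
Reactants: 15 (2Z)-6-(tert-butyldimethylsilyloxy)-2-[(1S)-1-hydroxy-4-methylpent-3-en-1-yl]dec-2-ene-4,9-diynal; 16 3-methylbut-2-enoyl chloride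
Product: 17 (2Z)-6-(tert-butyldimethylsilyloxy)-2-[(1S)-4-methyl-1-(3-methylbut-2-enoyloxy)pent-3-en-1-yl]dec-2-ene-4,9-diynal
Conditions: pyridine (3 equiv), CH2Cl2, 0 °C
Reagents that add atoms: none
Why: O-Acylation with the acid chloride in the presence of the weak base pyridine, which limits vinylketene formation (deconjugation of the senecioyl group); the C–O bond at the stereocentre is not broken, so the (S)-configuration is retained.

Step 11
Reactants: 17 (2Z)-6-(tert-butyldimethylsilyloxy)-2-[(1S)-4-methyl-1-(3-methylbut-2-enoyloxy)pent-3-en-1-yl]dec-2-ene-4,9-diynal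
Product: 20 (1S)-1-{5-[6-(tert-butyldimethylsilyloxy)-3-oxocyclohex-1-en-1-yl]furan-3-yl}-4-methylpent-3-en-1-yl 3-methylbut-2-enoate, via α-oxo gold carbene 18 (not isolated), via vinyl gold carbene 19 (not isolated)
Conditions: (IPr)AuNTf2 [IPr = 1,3-bis(2,6-diisopropylphenyl)imidazol-2-ylidene] (5 mol %), 8-methylquinoline N-oxide (1.3 equiv, syringe pump over 3 h), 4 Å molecular sieves, 1,2-dichloroethane (0.02 M), rt
Reagents that add atoms: 8-methylquinoline N-oxide, Cc1cccc2ccc[n+]([O-])c12
Why: Proposed new method: monovalent gold binds the unhindered terminal alkyne, the N-oxide oxygen adds to its internal carbon and 8-methylquinoline leaves to give α-oxo gold carbene 18, whose carbene CH is attacked by the propargylic-ether end of the internal alkyne (this makes the ring C=C bond between the future quinone CH and the furyl-bearing carbon) while the carbene character moves to the other alkyne carbon (19), where the cis-disposed aldehyde oxygen closes the furan and expels the catalyst. The closest known reaction types are the gold-catalysed oxidative cyclisation of hepta-1,6-diynes to six-membered enones (carbene/alkyne metathesis via a β-gold vinyl cation) and the collapse of β-acylvinyl metal carbenes to furans; their union on a 2-en-4-ynal acceptor is what is new. The carbocycle closes 6-exo-dig and the furan 5-exo-dig, at the two carbons of the same alkyne, and 7-endo closure is disfavoured because only the exo mode places the cationic carbon within reach of the aldehyde oxygen and in conjugation with the alkene. No stereocentre is formed: the (S)-ester carbon is a spectator held trans to the alkyne across the enal C=C, so that neither its ester carbonyl nor the prenyl alkene can reach the activated alkyne, and the silyloxy carbon stays an inconsequential epimer mixture. The step needs oxidation of the terminal rather than the internal alkyne (the enynal alkyne is electron-poor and flanked by a branched silyloxy carbon), alkyne capture of 18 before 1,5-C–H insertion or a second oxidation (π-nucleophile in a six-ring array, bulky IPr ligand, slow addition of the oxidant at high dilution) and oxygen capture of 19 before its oxidation (intramolecular and aromatising). If gold should trigger the enynal first, the 2-furyl gold carbene so formed has its carbene carbon on the very ring atom to be bonded and can reach 20 by attack of the terminal alkyne followed by oxidation, so both orders of events converge on one product.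

Step 12
Reactants: 20 (1S)-1-{5-[6-(tert-butyldimethylsilyloxy)-3-oxocyclohex-1-en-1-yl]furan-3-yl}-4-methylpent-3-en-1-yl 3-methylbut-2-enoate
Product: 21 (1S)-1-[5-(6-hydroxy-3-oxocyclohex-1-en-1-yl)furan-3-yl]-4-methylpent-3-en-1-yl 3-methylbut-2-enoate
Conditions: HF·pyridine, pyridine, THF, 0 °C to rt
Reagents that add atoms: none
Why: Fluoride-mediated cleavage of the secondary TBS ether with pyridine-buffered HF, conditions that spare the enone, the furan and the ester and avoid the base-induced isomerisation of the γ-hydroxy enone.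

Step 13
Reactants: 21 (1S)-1-[5-(6-hydroxy-3-oxocyclohex-1-en-1-yl)furan-3-yl]-4-methylpent-3-en-1-yl 3-methylbut-2-enoate
Product: 24 (1S)-1-[5-(3,6-dioxocyclohexa-1,4-dien-1-yl)furan-3-yl]-4-methylpent-3-en-1-yl 3-methylbut-2-enoate (CNP0314322.1), via ene-dione 22 (not isolated), via hydroquinone 23 (not isolated)
Conditions: activated MnO2 (20 equiv), CH2Cl2, rt
Reagents that add atoms: none
Why: Three known MnO2 events in sequence: allylic alcohol oxidation to ene-dione 22, enolisation of 22 on the oxide surface to the aromatic hydroquinone 23 (driven by aromatisation), and hydroquinone-to-quinone oxidation; the prenyl and senecioyl alkenes, the furan and the remote (S)-centre are inert to MnO2.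

**Compound list**
1 | 5-(trimethylsilyl)pent-4-yn-1-ol | C[Si](C)(C)C#CCCCO | starting material
2 | 5-(trimethylsilyl)pent-4-ynal | C[Si](C)(C)C#CCCC=O | intermediate
3 | ethynylmagnesium bromide | C#C[Mg]Br | starting material
4 | rac-7-(trimethylsilyl)hepta-1,6-diyn-3-ol | C#CC(O)CCC#C[Si](C)(C)C | intermediate
5 | rac-3-(tert-butyldimethylsilyloxy)-7-(trimethylsilyl)hepta-1,6-diyne | C#CC(CCC#C[Si](C)(C)C)O[Si](C)(C)C(C)(C)C | intermediate
6 | 4-methylpent-3-en-1-ol | CC(C)=CCCO | starting material
7 | 4-methylpent-3-enal | CC(C)=CCC=O | intermediate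
8 | methyl propiolate | C#CC(=O)OC | starting material
9 | (3-iodo-1-methoxypropa-1,2-dien-1-yl)oxytrimethylsilane (silyl allenolate, not isolated) | COC(=C=CI)O[Si](C)(C)C | intermediate
10 | methyl (2Z)-3-iodo-2-[(1S)-4-methyl-1-(trimethylsilyloxy)pent-3-en-1-yl]prop-2-enoate (not isolated) | I/C=C(\C(=O)OC)[C@@H](O[Si](C)(C)C)CC=C(C)C | intermediate
11 | methyl (2Z)-2-[(1S)-1-hydroxy-4-methylpent-3-en-1-yl]-3-iodoprop-2-enoate | I/C=C(\C(=O)OC)[C@@H](O)CC=C(C)C | intermediate
12 | methyl (2Z)-6-(tert-butyldimethylsilyloxy)-2-[(1S)-1-hydroxy-4-methylpent-3-en-1-yl]-10-(trimethylsilyl)dec-2-ene-4,9-diynoate (C6 epimers) | C[Si](C)(C)C#CCCC(O[Si](C)(C)C(C)(C)C)C#C/C=C(\C(=O)OC)[C@@H](O)CC=C(C)C | intermediate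
13 | methyl (2Z)-6-(tert-butyldimethylsilyloxy)-2-[(1S)-1-hydroxy-4-methylpent-3-en-1-yl]dec-2-ene-4,9-diynoate (C6 epimers) | C#CCCC(O[Si](C)(C)C(C)(C)C)C#C/C=C(\C(=O)OC)[C@@H](O)CC=C(C)C | intermediate
14 | (2E)-6-(tert-butyldimethylsilyloxy)-2-[(1S)-1-hydroxy-4-methylpent-3-en-1-yl]dec-2-ene-4,9-diyn-1-ol (C6 epimers) | C#CCCC(O[Si](C)(C)C(C)(C)C)C#C/C=C(\CO)[C@@H](O)CC=C(C)C | intermediate
15 | (2Z)-6-(tert-butyldimethylsilyloxy)-2-[(1S)-1-hydroxy-4-methylpent-3-en-1-yl]dec-2-ene-4,9-diynal (C6 epimers) | C#CCCC(O[Si](C)(C)C(C)(C)C)C#C/C=C(\C=O)[C@@H](O)CC=C(C)C | intermediate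
16 | 3-methylbut-2-enoyl chloride (senecioyl chloride) | CC(C)=CC(=O)Cl | starting material
17 | (2Z)-6-(tert-butyldimethylsilyloxy)-2-[(1S)-4-methyl-1-(3-methylbut-2-enoyloxy)pent-3-en-1-yl]dec-2-ene-4,9-diynal (C6 epimers) | C#CCCC(O[Si](C)(C)C(C)(C)C)C#C/C=C(\C=O)[C@@H](OC(=O)C=C(C)C)CC=C(C)C | intermediate
18 | α-oxo gold carbene from oxidation of the terminal alkyne of 17 (cation shown, NTf2 counter-ion, not isolated) | CC(C)c1cccc(C(C)C)c1N1C=C[N+](=C1[Au]=CC(=O)CCC(O[Si](C)(C)C(C)(C)C)C#C/C=C(\C=O)[C@@H](OC(=O)C=C(C)C)CC=C(C)C)c1c(C(C)C)cccc1C(C)C | intermediate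
19 | cyclohexenonyl vinyl gold carbene bearing the cis enal (cation shown, NTf2 counter-ion, not isolated) | CC(C)c1cccc(C(C)C)c1N1C=C[N+](=C1[Au]=C(/C=C(\C=O)[C@@H](OC(=O)C=C(C)C)CC=C(C)C)C1=CC(=O)CCC1O[Si](C)(C)C(C)(C)C)c1c(C(C)C)cccc1C(C)C | intermediate
20 | (1S)-1-{5-[6-(tert-butyldimethylsilyloxy)-3-oxocyclohex-1-en-1-yl]furan-3-yl}-4-methylpent-3-en-1-yl 3-methylbut-2-enoate (epimers at the silyloxy carbon) | O=C1C=C(c2cc(co2)[C@@H](OC(=O)C=C(C)C)CC=C(C)C)C(O[Si](C)(C)C(C)(C)C)CC1 | intermediate
21 | (1S)-1-[5-(6-hydroxy-3-oxocyclohex-1-en-1-yl)furan-3-yl]-4-methylpent-3-en-1-yl 3-methylbut-2-enoate (epimers at the carbinol carbon of the ring) | O=C1C=C(c2cc(co2)[C@@H](OC(=O)C=C(C)C)CC=C(C)C)C(O)CC1 | intermediate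
22 | (1S)-1-[5-(3,6-dioxocyclohex-1-en-1-yl)furan-3-yl]-4-methylpent-3-en-1-yl 3-methylbut-2-enoate (not isolated) | O=C1C=C(c2cc(co2)[C@@H](OC(=O)C=C(C)C)CC=C(C)C)C(=O)CC1 | intermediate
23 | (1S)-1-[5-(2,5-dihydroxyphenyl)furan-3-yl]-4-methylpent-3-en-1-yl 3-methylbut-2-enoate (not isolated) | Oc1ccc(O)c(c1)-c1cc(co1)[C@@H](OC(=O)C=C(C)C)CC=C(C)C | intermediate
24 | (1S)-1-[5-(3,6-dioxocyclohexa-1,4-dien-1-yl)furan-3-yl]-4-methylpent-3-en-1-yl 3-methylbut-2-enoate (CNP0314322.1) | CC(C)=CC[C@H](OC(=O)C=C(C)C)c1coc(C2=CC(=O)C=CC2=O)c1 | target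

**Count**
Total steps: 13. Longest linear sequence: 11 (steps 1–3 and 6–13).

**Steps most likely to fail**

Step 11. Gold may engage the enynal carbonyl–alkyne pair before the terminal alkyne. Either carbene may be oxidised a second time, or C–H insertion next to the silyloxy group may outrun alkyne capture. The fallback uses known chemistry only, sets out from 17 and returns at 20.
- Compound 17 is treated with (Ph3P)AuNTf2 and aqueous H2O2 in 1,4-dioxane. The known cyclisation of 2-en-4-yn-1-carbonyl compounds to 2-furyl gold carbenes, with oxidation to 2-acylfurans, runs alongside the known Markovnikov hydration of the terminal alkyne.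
- This should give the 1,5-diketone (1S)-1-{5-[2-(tert-butyldimethylsilyloxy)-5-oxohexanoyl]furan-3-yl}-4-methylpent-3-en-1-yl 3-methylbut-2-enoate F1.
- An intramolecular aldol condensation follows (pyrrolidine, AcOH, toluene, 60 °C, the ring-closing half of a Robinson annulation). Only the methyl carbon can reach the furyl ketone through a six-membered ring, so the same C=C bond forms and 20 results.

Step 5. The β,γ-double bond of the aldehyde may migrate into conjugation under the strongly Lewis acidic catalyst. Facial selectivity may also be poor for an unbranched aliphatic aldehyde. The fallback replaces asymmetric C–C bond formation by a racemic coupling plus resolution, sets out from 7 and 8 and returns at 11.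
- The milder MgI2-promoted halo-aldol (CH2Cl2, 0 °C) should give racemic methyl (2Z)-2-(1-hydroxy-4-methylpent-3-en-1-yl)-3-iodoprop-2-enoate F2.
- An acylative kinetic resolution follows with the benzotetramisole antipode that acylates the (R)-allylic alcohol faster (propionic anhydride, i-Pr2NEt, CHCl3, 0 °C, run past half conversion).
- This leaves the (S)-alcohol 11, which is separated by chromatography from methyl (2Z)-3-iodo-2-[(1R)-4-methyl-1-(propanoyloxy)pent-3-en-1-yl]prop-2-enoate F3.

Step 10. The amine may add to the electrophilic enynal by 1,6-addition or by SN2′ displacement of the newly made ester. The enal geometry may scramble, or the acyl group may deconjugate through the vinylketene. The fallback acylates at the alcohol oxidation level, sets out from 14 and returns at 17.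
- Selective silylation of the primary hydroxyl (TESCl, imidazole, CH2Cl2, −20 °C) gives the primary triethylsilyl ether of diol 14 F4.
- Steglich esterification (3-methylbut-2-enoic acid, DCC, DMAP, CH2Cl2, 0 °C) gives the senecioate of that silyl ether F5.
- Selective solvolysis of the primary TES ether (PPTS, MeOH, 0 °C) gives the primary allylic alcohol senecioate F6.
- F6 is oxidised at once with TEMPO/PhI(OAc)2 to 17, before acyl migration can set in.

**Further compounds**
F1 | step 11 | (1S)-1-{5-[2-(tert-butyldimethylsilyloxy)-5-oxohexanoyl]furan-3-yl}-4-methylpent-3-en-1-yl 3-methylbut-2-enoate | CC(=O)CCC(O[Si](C)(C)C(C)(C)C)C(=O)c1cc(co1)[C@@H](OC(=O)C=C(C)C)CC=C(C)C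
F2 | step 5 | racemic methyl (2Z)-2-(1-hydroxy-4-methylpent-3-en-1-yl)-3-iodoprop-2-enoate | I/C=C(\C(=O)OC)C(O)CC=C(C)C
F3 | step 5 | methyl (2Z)-3-iodo-2-[(1R)-4-methyl-1-(propanoyloxy)pent-3-en-1-yl]prop-2-enoate | I/C=C(\C(=O)OC)[C@H](OC(=O)CC)CC=C(C)C
F4 | step 10 | primary triethylsilyl ether of diol 14 | C#CCCC(O[Si](C)(C)C(C)(C)C)C#C/C=C(\CO[Si](CC)(CC)CC)[C@@H](O)CC=C(C)C
F5 | step 10 | senecioate of the primary triethylsilyl ether F4 | C#CCCC(O[Si](C)(C)C(C)(C)C)C#C/C=C(\CO[Si](CC)(CC)CC)[C@@H](OC(=O)C=C(C)C)CC=C(C)C
F6 | step 10 | primary allylic alcohol senecioate (desilylated F5) | C#CCCC(O[Si](C)(C)C(C)(C)C)C#C/C=C(\CO)[C@@H](OC(=O)C=C(C)C)CC=C(C)C
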